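Ring C is a resorcinol whose oxygens sit on C2' and C4', meta to one another, and which hangs from coumarin C3 through C1'. This is the pattern of a linear six-carbon chain with carbonyls at C2' and C4' and an aldehyde-level terminus at C6'. The route therefore disconnects C1'–C6'. In one operation, base folds a C3-bound (E)-6-methoxy-2,4-dioxohex-5-enyl chain by carbanion addition of C1' to C6', methanol loss and enolisation, creating the whole aromatic ring C without any cross-coupling. The precursor is the fully substituted 7-methoxy-6-prenylcoumarin carrying this chain on C3 and an allyl ether on O5, so that the final unmasking is neutral and spares the acid-sensitive prenyl/phenol pair.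

Key step: step 9

Assumption: the tricarbonyl compound 15 is drawn as its diketo tautomer although it should exist largely as an enol; the chain carbons of 15 are given the ring C locants C1' to C6', counted from the coumarin outward.

Step 1
Reactants: 1 2,6-dihydroxy-4-methoxybenzaldehyde; 2 succinic anhydride
Product: 3 (5-hydroxy-7-methoxy-2-oxo-2H-chromen-3-yl)acetic acid
Conditions: 2 (3 equiv), disodium succinate Na2C4H4O4 (1.2 equiv), neat, 170–180 °C; then 2 M NaOH, rt; HCl to pH 1
Reagents that add atoms: none
Why: In this Perkin-type condensation the succinate-generated enolate of the anhydride condenses with the aldehyde and either of the two equivalent ortho-hydroxyls lactonises onto the new acrylic carboxyl, leaving the second carboxyl as the C3 acetic acid, while the basic work-up cleaves any phenolic hemisuccinate and acidification re-closes the lactone.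

Step 2
Reactants: 3 (5-hydroxy-7-methoxy-2-oxo-2H-chromen-3-yl)acetic acid
Product: 4 methyl (5-hydroxy-7-methoxy-2-oxo-2H-chromen-3-yl)acetate
Conditions: MeOH, H2SO4 (cat.), reflux
Reagents that add atoms: methanol, CO
Why: Fischer esterification masks the acid for the alkylation steps, and the coumarin lactone and the phenol are stable to methanolic acid.

Step 3
Reactants: 4 methyl (5-hydroxy-7-methoxy-2-oxo-2H-chromen-3-yl)acetate; 5 3-chloro-3-methylbut-1-yne
Product: 6 methyl [7-methoxy-5-(2-methylbut-3-yn-2-yloxy)-2-oxo-2H-chromen-3-yl]acetate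
Conditions: 5 (2 equiv), DBU (2 equiv), CuCl2 (1 mol %), MeCN, 0 °C to rt
Reagents that add atoms: none
Why: Copper-catalysed O-propargylation of a phenol by a tertiary propargylic chloride is the standard entry to aryl 1,1-dimethylpropargyl ethers, and O5 is the only free hydroxyl.

Step 4
Reactants: 6 methyl [7-methoxy-5-(2-methylbut-3-yn-2-yloxy)-2-oxo-2H-chromen-3-yl]acetate
Product: 7 methyl [7-methoxy-5-(2-methylbut-3-en-2-yloxy)-2-oxo-2H-chromen-3-yl]acetate
Conditions: H2 (1 atm), Pd/CaCO3 poisoned with Pb(OAc)2, quinoline, EtOAc, rt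
Reagents that add atoms: none
Why: Lindlar-type semihydrogenation stops at the terminal alkene and leaves the conjugated, trisubstituted C3=C4 bond of the coumarin untouched.

Step 5
Reactants: 7 methyl [7-methoxy-5-(2-methylbut-3-en-2-yloxy)-2-oxo-2H-chromen-3-yl]acetate
Product: 9 methyl [5-hydroxy-7-methoxy-6-(3-methylbut-2-en-1-yl)-2-oxo-2H-chromen-3-yl]acetate, via ortho-dienone 8 (not isolated)
Conditions: N,N-diethylaniline, 130–140 °C, N2
Reagents that add atoms: none
Why: The aromatic Claisen rearrangement of the 1,1-dimethylallyl ether delivers the allyl terminus to C6, the only ortho position of O5 that bears hydrogen, so the prenyl group arrives regiospecifically and dienone 8 rearomatises by tautomerisation in the basic solvent.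

Step 6
Reactants: 9 methyl [5-hydroxy-7-methoxy-6-(3-methylbut-2-en-1-yl)-2-oxo-2H-chromen-3-yl]acetate
Product: 10 methyl [5-(allyloxy)-7-methoxy-6-(3-methylbut-2-en-1-yl)-2-oxo-2H-chromen-3-yl]acetate
Conditions: allyl bromide, K2CO3, DMF, rt
Reagents that add atoms: allyl bromide, C=CCBr
Why: Williamson etherification of the phenoxide installs a group that withstands hydroxide, enolates and methoxide and is later removed without acid, and carbonate is too weak to alkylate the ester methylene.

Step 7
Reactants: 10 methyl [5-(allyloxy)-7-methoxy-6-(3-methylbut-2-en-1-yl)-2-oxo-2H-chromen-3-yl]acetate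
Product: 11 [5-(allyloxy)-7-methoxy-6-(3-methylbut-2-en-1-yl)-2-oxo-2H-chromen-3-yl]acetic acid
Conditions: LiOH, THF/H2O, rt; then 1 M HCl to pH 2
Reagents that add atoms: lithium hydroxide, [Li+].[OH-]
Why: Saponification frees the acid, any lactone opened by hydroxide re-closes from the cis-cinnamate on acidification, and the acid work-up is harmless because no free phenol sits next to the prenyl group.

Step 8
Reactants: 11 [5-(allyloxy)-7-methoxy-6-(3-methylbut-2-en-1-yl)-2-oxo-2H-chromen-3-yl]acetic acid; 12 (E)-4-methoxybut-3-en-2-one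
Product: 15 (E)-6-[5-(allyloxy)-7-methoxy-6-(3-methylbut-2-en-1-yl)-2-oxo-2H-chromen-3-yl]-1-methoxyhex-1-ene-3,5-dione, via lithium enolate 13 (not isolated), via acyl imidazolide 14 (not isolated)
Conditions: flask A: 11, CDI (1.1 equiv), THF, rt; flask B: 12 (3.5 equiv), LiN(SiMe3)2 (3.5 equiv), THF, −78 °C; A added to B at −78 °C; AcOH quench at −78 °C, pH 7 buffer work-up
Reagents that add atoms: none
Why: Claisen-type C-acylation of the kinetic methyl-side lithium enolate of a β-methoxy enone by an acyl imidazolide is an established route to 1-methoxyhex-1-ene-3,5-diones; the excess enolate absorbs the imidazole N–H and the acidic diketone proton, the low temperature keeps the lactone out of play, and the E geometry of 12 is carried through unchanged.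

Step 9
Reactants: 15 (E)-6-[5-(allyloxy)-7-methoxy-6-(3-methylbut-2-en-1-yl)-2-oxo-2H-chromen-3-yl]-1-methoxyhex-1-ene-3,5-dione
Product: 18 5-(allyloxy)-3-(2,4-dihydroxyphenyl)-7-methoxy-6-(3-methylbut-2-en-1-yl)-2H-chromen-2-one, via methoxy diketone adduct 16 (not isolated), via cyclohexenedione tautomer 17 (not isolated)
Conditions: NaOMe (4 equiv), MeOH, rt to 50 °C; then AcOH to pH 5
Reagents that add atoms: none
Why: Methoxide first forms the C2'/C4' diketonate and then, in a small equilibrium share, deprotonates C1', the methylene flanked by the C2' carbonyl and the coumarin C3=C4 π-system; this carbanion adds to the β-methoxy enone carbon C6' to give adduct 16, which expels methoxide to 17, and 17 enolises irreversibly to the resorcinol. The closest known reaction type is the base-induced aldol-type folding of 3,5-dioxo aldehyde equivalents and triketones into resorcinols. Ring C closes in a 6-endo-trig mode with respect to the C5'=C6' bond, and the E geometry of the methoxyvinyl group does not matter because C6' becomes tetrahedral before methoxide leaves. No stereocentre remains, since the two sp3 centres of 16 are erased on aromatisation. The selectivity needed is C- over O-cyclisation: attack through the C2' enolate oxygen would give a 2-substituted 4-pyranone, but methoxide re-adds at its C6' and reopens it, so the material should drain through the irreversible aromatisation. A lactone opened by methoxide re-closes on acidification, and the allyl ether and the prenyl group are inert to base.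

Step 10
Reactants: 18 5-(allyloxy)-3-(2,4-dihydroxyphenyl)-7-methoxy-6-(3-methylbut-2-en-1-yl)-2H-chromen-2-one
Product: 19 3-(2,4-dihydroxyphenyl)-5-hydroxy-7-methoxy-6-(3-methylbut-2-en-1-yl)-2H-chromen-2-one (CNP0305155.0)
Conditions: Pd(PPh3)4 (5 mol %), morpholine (10 equiv), THF, rt
Reagents that add atoms: none
Why: In this Tsuji–Trost-type deallylation zerovalent palladium ionises the allyl aryl ether to a π-allyl complex that morpholine captures, so O5 is freed under neutral conditions that cannot cyclise the C5 hydroxyl onto the C6 prenyl group.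

Compound list
1 | 2,6-dihydroxy-4-methoxybenzaldehyde | COc1cc(O)c(C=O)c(O)c1 | starting material
2 | succinic anhydride | O=C1CCC(=O)O1 | starting material
3 | (5-hydroxy-7-methoxy-2-oxo-2H-chromen-3-yl)acetic acid | COc1cc(O)c2cc(CC(=O)O)c(=O)oc2c1 | intermediate
4 | methyl (5-hydroxy-7-methoxy-2-oxo-2H-chromen-3-yl)acetate | COc1cc(O)c2cc(CC(=O)OC)c(=O)oc2c1 | intermediate
5 | 3-chloro-3-methylbut-1-yne | CC(C)(Cl)C#C | starting material
6 | methyl [7-methoxy-5-(2-methylbut-3-yn-2-yloxy)-2-oxo-2H-chromen-3-yl]acetate | COc1cc(OC(C)(C)C#C)c2cc(CC(=O)OC)c(=O)oc2c1 | intermediate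
7 | methyl [7-methoxy-5-(2-methylbut-3-en-2-yloxy)-2-oxo-2H-chromen-3-yl]acetate | COc1cc(OC(C)(C)C=C)c2cc(CC(=O)OC)c(=O)oc2c1 | intermediate
8 | methyl [7-methoxy-6-(3-methylbut-2-en-1-yl)-2,5-dioxo-5,6-dihydro-2H-chromen-3-yl]acetate (ortho-dienone, racemic at C6, not isolated) | COC1=CC2=C(C=C(CC(=O)OC)C(=O)O2)C(=O)C1CC=C(C)C | intermediate
9 | methyl [5-hydroxy-7-methoxy-6-(3-methylbut-2-en-1-yl)-2-oxo-2H-chromen-3-yl]acetate | COc1cc2oc(=O)c(CC(=O)OC)cc2c(O)c1CC=C(C)C | intermediate
10 | methyl [5-(allyloxy)-7-methoxy-6-(3-methylbut-2-en-1-yl)-2-oxo-2H-chromen-3-yl]acetate | COc1cc2oc(=O)c(CC(=O)OC)cc2c(OCC=C)c1CC=C(C)C | intermediate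
11 | [5-(allyloxy)-7-methoxy-6-(3-methylbut-2-en-1-yl)-2-oxo-2H-chromen-3-yl]acetic acid | COc1cc2oc(=O)c(CC(=O)O)cc2c(OCC=C)c1CC=C(C)C | intermediate
12 | (E)-4-methoxybut-3-en-2-one | CO/C=C/C(C)=O | starting material
13 | lithium (E)-4-methoxybuta-1,3-dien-2-olate (not isolated) | [Li+].[O-]C(=C)/C=C/OC | intermediate
14 | 1-{[5-(allyloxy)-7-methoxy-6-(3-methylbut-2-en-1-yl)-2-oxo-2H-chromen-3-yl]acetyl}-1H-imidazole (not isolated) | COc1cc2oc(=O)c(CC(=O)n3ccnc3)cc2c(OCC=C)c1CC=C(C)C | intermediate
15 | (E)-6-[5-(allyloxy)-7-methoxy-6-(3-methylbut-2-en-1-yl)-2-oxo-2H-chromen-3-yl]-1-methoxyhex-1-ene-3,5-dione | COc1cc2oc(=O)c(CC(=O)CC(=O)/C=C/OC)cc2c(OCC=C)c1CC=C(C)C | intermediate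
16 | 5-(allyloxy)-7-methoxy-3-(2-methoxy-4,6-dioxocyclohexyl)-6-(3-methylbut-2-en-1-yl)-2H-chromen-2-one (diastereomer mixture, not isolated) | COC1CC(=O)CC(=O)C1c1cc2c(OCC=C)c(CC=C(C)C)c(OC)cc2oc1=O | intermediate
17 | 5-(allyloxy)-3-(2,4-dioxocyclohex-5-en-1-yl)-7-methoxy-6-(3-methylbut-2-en-1-yl)-2H-chromen-2-one (racemic, not isolated) | O=C1C=CC(c2cc3c(OCC=C)c(CC=C(C)C)c(OC)cc3oc2=O)C(=O)C1 | intermediate
18 | 5-(allyloxy)-3-(2,4-dihydroxyphenyl)-7-methoxy-6-(3-methylbut-2-en-1-yl)-2H-chromen-2-one | COc1cc2oc(=O)c(-c3ccc(O)cc3O)cc2c(OCC=C)c1CC=C(C)C | intermediate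
19 | 3-(2,4-dihydroxyphenyl)-5-hydroxy-7-methoxy-6-(3-methylbut-2-en-1-yl)-2H-chromen-2-one | COc1cc2oc(=O)c(-c3ccc(O)cc3O)cc2c(O)c1CC=C(C)C | target

Total step count: 10. Longest linear sequence: 10 steps (1 to 19).

Steps most likely to fail

Step 9. The chain may stop at the O-cyclised stage instead of funnelling on, or methoxide may cleave the tricarbonyl chain by retro-Claisen attack before C1' closes onto C6'. The fallback sets out from 15 and commits to O-cyclisation on purpose. Catalytic CF3CO2H in toluene at rt should give 2-{[5-(allyloxy)-7-methoxy-6-(3-methylbut-2-en-1-yl)-2-oxo-2H-chromen-3-yl]methyl}-4H-pyran-4-one F1, which is purified. Heating F1 with aqueous KOH in MeOH should let hydroxide add at pyranone C6 and open the ring to 6-[5-(allyloxy)-7-methoxy-6-(3-methylbut-2-en-1-yl)-2-oxo-2H-chromen-3-yl]-3,5-dioxohexanal F2, which is not isolated. Intramolecular aldol condensation of C1' onto the formyl carbon and dehydration then build ring C, and acidification to pH 2 re-closes the lactone. The fallback returns to the route at 18.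

Step 8. The acidic methylene of the acyl imidazolide may be deprotonated, leading to ketene formation and self-condensation, or the enolate may attack the lactone carbonyl in competition with C-acylation. The fallback sets out from 11 and uses no base. Oxalyl chloride with catalytic DMF in CH2Cl2 should give [5-(allyloxy)-7-methoxy-6-(3-methylbut-2-en-1-yl)-2-oxo-2H-chromen-3-yl]acetyl chloride F3. A Mukaiyama-type C-acylation of (E)-1-methoxy-3-(trimethylsilyloxy)buta-1,3-diene by F3 follows in CH2Cl2 from −78 °C to rt, with catalytic ZnCl2 if needed. The silyl enol ether terminus should be acylated with loss of the silyl group. The fallback returns to the route at 15.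

Step 1. The electron-rich dihydroxybenzaldehyde may decompose or be O-acylated in the hot melt faster than it condenses. The fallback sets out from 1 and replaces the Perkin condensation by a Wittig olefination with lactonisation. Dimethyl 2-(triphenylphosphoranylidene)butanedioate F4 is made from methyl (triphenylphosphoranylidene)acetate (2 equiv) and methyl bromoacetate by transylidation in EtOAc. Heating 1 with F4 in N,N-diethylaniline at reflux should give dimethyl (E)-2-(2,6-dihydroxy-4-methoxybenzylidene)butanedioate F5. At that temperature F5 should isomerise about the double bond and lactonise with loss of methanol. The fallback returns to the route at 4 and makes step 2 unnecessary.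

Further compounds
F1 | step 9 | 2-{[5-(allyloxy)-7-methoxy-6-(3-methylbut-2-en-1-yl)-2-oxo-2H-chromen-3-yl]methyl}-4H-pyran-4-one | COc1cc2oc(=O)c(Cc3cc(=O)cco3)cc2c(OCC=C)c1CC=C(C)C
F2 | step 9 | 6-[5-(allyloxy)-7-methoxy-6-(3-methylbut-2-en-1-yl)-2-oxo-2H-chromen-3-yl]-3,5-dioxohexanal | COc1cc2oc(=O)c(CC(=O)CC(=O)CC=O)cc2c(OCC=C)c1CC=C(C)C
F3 | step 8 | [5-(allyloxy)-7-methoxy-6-(3-methylbut-2-en-1-yl)-2-oxo-2H-chromen-3-yl]acetyl chloride | COc1cc2oc(=O)c(CC(=O)Cl)cc2c(OCC=C)c1CC=C(C)C
F4 | step 1 | dimethyl 2-(triphenylphosphoranylidene)butanedioate | COC(=O)CC(C(=O)OC)=P(c1ccccc1)(c1ccccc1)c1ccccc1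
F5 | step 1 | dimethyl (E)-2-(2,6-dihydroxy-4-methoxybenzylidene)butanedioate | COC(=O)C/C(C(=O)OC)=C\c1c(O)cc(OC)cc1O
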